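## Overview

- **Locants.** The carbocycle is C1 (lactone O-CH), C2 (ring-fusion CH), C3 (CH2), C4 (CHOH), C5 (CHCH3), C6 (C(OH)-acyl) and C7 (CH-O-isovaleryl). The "lower face" is the face that carries C1-O.
- **Cuts.** The retrosynthesis cuts the propenyl-C(=O) bond of the crotonoyl group, then the C7-O ester bond, then the lactone carbonyl carbon (CO placed between C1-O and an ethynyl group on C2), and last the ring bonds C5-C6 and C1-C2.
- **Enabling feature.** The seven-membered ring is a masked cyclohepta-1,4-diene: C6=C7 is the enol silane of a C7-keto C6-ester and C3=C4 is the enol silane of a C4 ketone. Its three remaining sp3 carbons C1, C2 and C5 hold O, C and CH3 on one face, which is the pattern a vinylcarbenoid (C6-C7-C1) and a diene (C5-C4-C3-C2) give in a [4+3] union.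
- **Forward order.** Two short fragments meet in the [4+3], which closes the carbocycle. A temporary gamma-lactone bridge C4-O-C(=O)-C6 follows, then the alpha-methylene-gamma-lactone on C1-O/C2 by cyclocarbonylation, then the C7 ester. The bridge, by then an acetal, is finally opened to take up the propenyl group.
- **Stereochemistry.** The chiral dirhodium catalyst fixes C5. The three alkene geometries and the boat Cope transition state relay this to C1 and C2. C1-OH steers oxygen to the lower face of C6. C6-OH and C1-OH hand hydride to the lower faces of C7 and C4. The E enone comes from (E)-1-bromopropene.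

Key step: step 6

Abbreviations: PMB = 4-methoxybenzyl; TBS = t-BuMe2Si; TES = Et3Si; TIPS = i-Pr3Si; Rh2(PTAD)4 = dirhodium tetrakis[(1-adamantyl)(phthalimido)acetate].

Assumption: the high induction known for Rh2(PTAD)4 with unsubstituted 3-siloxy-2-diazobut-3-enoates is taken to carry over to 4. Both ligand antipodes are accessible, and the configuration of the first adduct settles the choice.

## Route

Step 1
Reactants: 1 methyl 4-chloroacetoacetate
Product: 2 methyl 4-(4-methoxybenzyloxy)-3-oxobutanoate
Conditions: PMBOH (1.1 equiv), NaH (2.2 equiv), THF, 0 °C to rt; then 1 M HCl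
Reagents that add atoms: 4-methoxybenzyl alcohol, COc1ccc(CO)cc1
Why: Williamson ether synthesis, in which the alkoxide displaces the activated primary chloride next to the ketone while the second equivalent of NaH holds the beta-keto ester as its enolate and so keeps alkoxide away from both carbonyl groups.

Step 2
Reactants: 2 methyl 4-(4-methoxybenzyloxy)-3-oxobutanoate
Product: 3 methyl 2-diazo-4-(4-methoxybenzyloxy)-3-oxobutanoate
Conditions: 4-acetamidobenzenesulfonyl azide (1.1 equiv), Et3N (1.2 equiv), MeCN, 0 °C to rt
Reagents that add atoms: 4-acetamidobenzenesulfonyl azide, CC(=O)Nc1ccc(cc1)S(=O)(=O)N=[N+]=[N-]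
Why: Regitz diazo transfer, in which the amine-generated enolate of the 1,3-dicarbonyl attacks the terminal azide nitrogen and the sulfonamide departs, a standard reaction of acetoacetates that leaves the benzylic ether alone.

Step 3
Reactants: 3 methyl 2-diazo-4-(4-methoxybenzyloxy)-3-oxobutanoate
Product: 4 fragment 1 methyl (Z)-3-(tert-butyldimethylsilyloxy)-2-diazo-4-(4-methoxybenzyloxy)but-3-enoate
Conditions: TBSOTf (1.2 equiv), Et3N (1.5 equiv), CH2Cl2, 0 °C
Reagents that add atoms: tert-butyldimethylsilyl trifluoromethanesulfonate, CC(C)(C)[Si](C)(C)OS(=O)(=O)C(F)(F)F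
Why: Soft enolisation and O-silylation of a 2-diazo-3-oxo ester that can enolise only towards C4, the PMBO group settling trans to the bulky diazo ester carbon (cis to OSi, hence Z) to avoid allylic strain, as 4-substituted members of this class do.

Step 4
Reactants: 5 3-(triisopropylsilyl)prop-2-ynal; 6 diethyl (2-oxobutyl)phosphonate
Product: 7 (E)-7-(triisopropylsilyl)hept-4-en-6-yn-3-one
Conditions: LiCl (1.2 equiv), i-Pr2NEt (1.1 equiv), MeCN, rt
Reagents that add atoms: none
Why: Horner-Wadsworth-Emmons olefination under Masamune-Roush conditions, where the lithium-chelated keto phosphonate is deprotonated by the amine, mildly enough for the base-sensitive ynal, and the stabilised anion gives the E alkene.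

Step 5
Reactants: 7 (E)-7-(triisopropylsilyl)hept-4-en-6-yn-3-one
Product: 8 fragment 2 (2Z,4E)-3-(triethylsilyloxy)-7-(triisopropylsilyl)hepta-2,4-dien-6-yne
Conditions: TESOTf (1.2 equiv), Et3N (1.5 equiv), Et2O, -78 to 0 °C
Reagents that add atoms: triethylsilyl trifluoromethanesulfonate, CC[Si](CC)(CC)OS(=O)(=O)C(F)(F)F
Why: Silyl triflate/amine enolisation of an ethyl enone, which can lose a proton only from its CH2 group and gives the Z enol silane (CH3 cis to OSi) because the methyl group turns away from the alkenyl residue in the O-silylated oxocarbenium ion.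

Step 6
Reactants: 4 fragment 1 methyl (Z)-3-(tert-butyldimethylsilyloxy)-2-diazo-4-(4-methoxybenzyloxy)but-3-enoate; 8 fragment 2 (2Z,4E)-3-(triethylsilyloxy)-7-(triisopropylsilyl)hepta-2,4-dien-6-yne
Product: 10 all-cis cycloheptadiene bis(enol silane), via cis-divinylcyclopropane 9 (not isolated)
Conditions: Rh2(PTAD)4 (2 mol %, enantiomer giving the C5 configuration drawn), 8 (2.5 equiv), degassed hexanes, -20 °C to rt, 4 (in a little toluene) added over 4 h; then 50 °C, 2 h; excess 8 recovered
Reagents that add atoms: none
Why: Proposed new method: loss of dinitrogen from 4 on the divalent-rhodium dimer gives a donor/acceptor vinylcarbenoid whose carbene carbon C6 is attacked by the CH(CH3) terminus C5 of the siloxy alkene of 8, the developing cation at C4 being carried by its siloxy and alkenyl groups, C4-C6 closure then gives cyclopropane 9 with its two alkenyl arms cis, and a [3,3] shift breaks C4-C6 as C1-C2 forms. The closest known reaction type is the dirhodium tetracarboxylate-catalysed tandem cyclopropanation/Cope rearrangement of 3-siloxy-2-diazobut-3-enoates with 1,3-dienes, highly enantioselective with this adamantyl-phthalimido ligand; not yet shown are an alkoxy group on the vinyl terminus of the carbenoid and a trisubstituted alkene of a 2-siloxydiene as the site of cyclopropanation. The three-membered ring closes by an asynchronous concerted [2+1] addition and the seven-membered carbocycle by a strain-releasing divinylcyclopropane Cope rearrangement through an endo boat transition state, so that the net [4+3] union makes C5-C6 and C1-C2. C5 is set by the catalyst, whose ligand wall selects the alkene face in the first C-C bond, and its methyl group ends trans to both arms because the addition is stereospecific for the Z enol silane of 8, while C1 and C2 are set by the boat, in which the PMBO group (trans to C6 in Z-4) and the alkynyl group (E alkene of 8) both point outwards, which puts C1-O, C2-C and C5-CH3 on one face. The step needs site selectivity for the siloxy alkene and reaction at the carbene carbon instead of the vinylogous terminus: the siloxy alkene is by far the most electron-rich pi bond, the other alkene is a trans-disubstituted enyne of a kind such carbenoids leave alone, the alkyne is walled in by TIPS, the substituted vinyl terminus and the hydrocarbon solvent disfavour vinylogous attack, and the PMBO group, held trans to the carbene, is out of reach for C-H insertion. Should some trans-dialkenyl cyclopropane form, its donor-acceptor C4-C6 bond can open and reclose on warming and so supply the isomer that is able to rearrange.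

Step 7
Reactants: 10 all-cis cycloheptadiene bis(enol silane)
Product: 11 C4 ketone with C1-OPMB and intact C6=C7 TBS enol ether
Conditions: PPTS (0.1 equiv), THF-H2O 10:1, 0 °C
Reagents that add atoms: none
Why: Acid-catalysed silyl enol ether hydrolysis, selective because C-protonation of the electron-rich TES enol ether at C3 is far faster than that of the bulkier, ester-conjugated TBS enol ether, and harmless to stereochemistry because C3 becomes CH2 and the weakly acidic medium does not enolise C5.

Step 8
Reactants: 11 C4 ketone with C1-OPMB and intact C6=C7 TBS enol ether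
Product: 12 C4 ketone with free C1-OH and intact C6=C7 TBS enol ether
Conditions: DDQ (1.3 equiv), CH2Cl2-pH 7 buffer (KH2PO4/K2HPO4) 10:1, 0 °C; used without storage
Reagents that add atoms: none
Why: Oxidative PMB ether cleavage by hydride abstraction from the electron-rich benzylic position, tolerated by the ester-deactivated enol silane, with the buffer excluding the acid or base that would epimerise C5 or move the silyl group to C1-O.

Step 9
Reactants: 12 C4 ketone with free C1-OH and intact C6=C7 TBS enol ether
Product: 14 C6-silyloxy C7-ketone, via siloxy epoxide 13 (not isolated)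
Conditions: VO(acac)2 (10 mol %), t-BuOOH (decane, 1.5 equiv), CH2Cl2, 0 °C to rt
Reagents that add atoms: tert-butyl hydroperoxide, CC(C)(C)OO
Why: Hydroxyl-directed epoxidation merged with a Rubottom oxidation, in which the C1 alkoxide binds the pentavalent vanadium peroxide formed from VO(acac)2 and t-BuOOH and hands oxygen to the lower face of the allylic C6=C7 bond, which sets C6, after which siloxy epoxide 13 opens at C7 and the silyl group shifts to the new C6 oxygen to leave the C7 ketone.

Step 10
Reactants: 14 C6-silyloxy C7-ketone
Product: 15 alpha-hydroxy beta-keto ester with C6-OH on the lower face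
Conditions: HF·pyridine, extra pyridine, THF, 0 °C
Reagents that add atoms: none
Why: Fluoride desilylation in a weakly acidic medium, which frees the tertiary C6-OH without the base that would trigger retro-aldol or retro-Claisen cleavage of this polycarbonyl array and which leaves the alkynyl-TIPS bond intact.

Step 11
Reactants: 15 alpha-hydroxy beta-keto ester with C6-OH on the lower face
Product: 16 tetraol methyl ester
Conditions: Me4NBH(OAc)3 (8 equiv), MeCN-AcOH 1:1, -30 to 0 °C; aq. potassium sodium tartrate
Reagents that add atoms: none
Why: Evans-Saksena reduction, in which C6-OH and C1-OH exchange onto boron and deliver hydride internally to the lower faces of the alpha-hydroxy C7 ketone and the beta-hydroxy C4 ketone, so both new hydroxyls appear on the upper face anti to C6-OH, while the unbound reagent is too weak to reduce ketone or ester.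

Step 12
Reactants: 16 tetraol methyl ester
Product: 17 bridged gamma-lactone triol
Conditions: camphorsulfonic acid (10 mol %), toluene, 4 Å molecular sieves, 50 °C
Reagents that add atoms: none
Why: Acid-catalysed lactonisation (transesterification), open only to C4-OH because it alone shares the upper face with the C6 ester at five-ring distance, so C4-OH is masked and any C4 epimer from step 11 stays open and can be separated.

Step 13
Reactants: 17 bridged gamma-lactone triol
Product: 18 bridged lactol triol
Conditions: i-Bu2AlH (5 equiv), CH2Cl2, -78 °C; MeOH, aq. potassium sodium tartrate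
Reagents that add atoms: none
Why: Partial reduction of a lactone to the lactol, in which three equivalents are spent on the hydroxyls and the bicyclic aluminium hemiacetal holds at -78 °C against a second hydride, the silyl alkyne being inert at this temperature.

Step 14
Reactants: 18 bridged lactol triol
Product: 19 bridged methyl acetal triol
Conditions: MeOH, PPTS (0.1 equiv), rt
Reagents that add atoms: methanol, CO
Why: Fischer-type acetalisation through the cyclic oxocarbenium ion, which caps the only hemiacetal hydroxyl, either anomer being acceptable since the centre is erased in step 18.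

Step 15
Reactants: 19 bridged methyl acetal triol
Product: 20 terminal alkyne triol
Conditions: Bu4NF (1.2 equiv), THF, 0 °C
Reagents that add atoms: none
Why: Fluoride protodesilylation of an alkynylsilane, uncomplicated here because the triol acetal holds no base-sensitive group.

Step 16
Reactants: 20 terminal alkyne triol
Product: 21 alpha-methylene-gamma-lactone with free C7-OH
Conditions: PdCl2 (5 mol %), PPh3 (10 mol %), SnCl2 (5 mol %), CO (8 atm), MeCN, 70 °C
Reagents that add atoms: carbon monoxide, [C-]#[O+]
Why: Palladium-catalysed cyclocarbonylation of a homopropargylic alcohol, in which C1-OH and CO form an alkoxycarbonyl complex of divalent palladium, the cis ethynyl group on C2 inserts syn (5-exo-dig) and protonolysis releases the methylene lactone, whereas C7-OH lies on the other face and would need a six-membered ring, and no stereocentre is touched.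

Step 17
Reactants: 21 alpha-methylene-gamma-lactone with free C7-OH; 22 isovaleric anhydride
Product: 23 C7 isovalerate
Conditions: 22 (1.5 equiv), DMAP (0.2 equiv), pyridine, CH2Cl2, 0 °C to rt
Reagents that add atoms: none
Why: DMAP-catalysed acylation through the acylpyridinium ion, which reaches the only secondary hydroxyl (C7) and leaves the crowded tertiary C6-OH unchanged.

Step 18
Reactants: 23 C7 isovalerate
Product: 24 bridged lactol isovalerate
Conditions: 1 M aq. HCl-THF 1:3, 45 °C
Reagents that add atoms: water, O
Why: Specific-acid hydrolysis of the mixed acetal through the bridged oxocarbenium ion, under dilute acid that the isovalerate and the methylene lactone withstand.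

Step 19
Reactants: 24 bridged lactol isovalerate; 25 (E)-1-bromopropene
Product: 27 allylic alcohol (either carbinol epimer), via hydroxy aldehyde 26 (not isolated)
Conditions: CrCl2 (8 equiv), NiCl2 (0.1 equiv), 25 (4 equiv), DMF-THF, rt
Reagents that add atoms: none
Why: Nozaki-Hiyama-Kishi reaction, in which zerovalent nickel inserts into the C-Br bond with retention, the E-propenyl group passes to trivalent chromium and this mild nucleophile adds only to the aldehyde 26 released by the lactol, sparing both esters and the methylene lactone, the new carbinol centre needing no control because step 20 removes it.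

Step 20
Reactants: 27 allylic alcohol (either carbinol epimer)
Product: 28 target CNP0186412.1
Conditions: activated MnO2 (20 equiv), CH2Cl2, rt
Reagents that add atoms: none
Why: Allylic-selective oxidation on the MnO2 surface, where only the carbinol next to the propenyl group is activated, so the saturated C4-OH and the tertiary C6-OH remain and the E alkene is kept.

## Compound list

1 | methyl 4-chloroacetoacetate | COC(=O)CC(=O)CCl | starting material
2 | methyl 4-(4-methoxybenzyloxy)-3-oxobutanoate | COC(=O)CC(=O)COCc1ccc(OC)cc1 | intermediate
3 | methyl 2-diazo-4-(4-methoxybenzyloxy)-3-oxobutanoate | COC(=O)C(=[N+]=[N-])C(=O)COCc1ccc(OC)cc1 | intermediate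
4 | fragment 1, methyl (Z)-3-(tert-butyldimethylsilyloxy)-2-diazo-4-(4-methoxybenzyloxy)but-3-enoate (PMBO cis to OTBS, trans to the diazo carbon) | COC(=O)C(=[N+]=[N-])/C(O[Si](C)(C)C(C)(C)C)=C/OCc1ccc(OC)cc1 | intermediate
5 | 3-(triisopropylsilyl)prop-2-ynal | O=CC#C[Si](C(C)C)(C(C)C)C(C)C | starting material
6 | diethyl (2-oxobutyl)phosphonate | CCC(=O)CP(=O)(OCC)OCC | starting material
7 | (E)-7-(triisopropylsilyl)hept-4-en-6-yn-3-one | CCC(=O)/C=C/C#C[Si](C(C)C)(C(C)C)C(C)C | intermediate
8 | fragment 2, (2Z,4E)-3-(triethylsilyloxy)-7-(triisopropylsilyl)hepta-2,4-dien-6-yne | C/C=C(O[Si](CC)(CC)CC)/C=C/C#C[Si](C(C)C)(C(C)C)C(C)C | intermediate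
9 | cis-divinylcyclopropane: C6 bears CO2Me and the (Z)-1-OTBS-2-OPMB-ethenyl arm, C4 bears OTES and the (E)-enynyl arm, C5 bears CH3; the two arms are cis, and CH3, OTES and CO2Me lie on the other face | COC(=O)[C@@]1(/C(O[Si](C)(C)C(C)(C)C)=C/OCc2ccc(OC)cc2)[C@@H](C)[C@]1(O[Si](CC)(CC)CC)/C=C/C#C[Si](C(C)C)(C(C)C)C(C)C | intermediate
10 | cycloheptadiene: C3=C4(OTES), C6(CO2Me)=C7(OTBS); C1-OPMB, C2-C≡C-TIPS and C5-CH3 all on the lower face | COc1ccc(CO[C@@H]2[C@H](C#C[Si](C(C)C)(C(C)C)C(C)C)C=C(O[Si](CC)(CC)CC)[C@H](C)C(C(=O)OC)=C2O[Si](C)(C)C(C)(C)C)cc1 | intermediate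
11 | C4 ketone, C3H2, C1-OPMB, C6=C7 TBS enol ether | COc1ccc(CO[C@@H]2[C@H](C#C[Si](C(C)C)(C(C)C)C(C)C)CC(=O)[C@H](C)C(C(=O)OC)=C2O[Si](C)(C)C(C)(C)C)cc1 | intermediate
12 | C4 ketone with free C1-OH, C6=C7 TBS enol ether | O[C@@H]1[C@H](C#C[Si](C(C)C)(C(C)C)C(C)C)CC(=O)[C@H](C)C(C(=O)OC)=C1O[Si](C)(C)C(C)(C)C | intermediate
13 | siloxy epoxide, epoxide oxygen on the lower face of C6-C7 | O[C@@H]1[C@H](C#C[Si](C(C)C)(C(C)C)C(C)C)CC(=O)[C@H](C)[C@]2(C(=O)OC)O[C@]12O[Si](C)(C)C(C)(C)C | intermediate
14 | C6-OTBS (lower face), C6-CO2Me (upper face), C7 and C4 ketones, C1-OH | O[C@@H]1[C@H](C#C[Si](C(C)C)(C(C)C)C(C)C)CC(=O)[C@H](C)[C@@](O[Si](C)(C)C(C)(C)C)(C(=O)OC)C1=O | intermediate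
15 | alpha-hydroxy beta-keto ester, C6-OH on the face of C1-OH | O[C@@H]1[C@H](C#C[Si](C(C)C)(C(C)C)C(C)C)CC(=O)[C@H](C)[C@@](O)(C(=O)OC)C1=O | intermediate
16 | tetraol methyl ester, C4-OH and C7-OH on the upper face, C1-OH and C6-OH on the lower face | O[C@@H]1[C@H](C#C[Si](C(C)C)(C(C)C)C(C)C)C[C@@H](O)[C@H](C)[C@@](O)(C(=O)OC)[C@H]1O | intermediate
17 | bridged gamma-lactone (C4-O to the C6 carboxyl, upper face), free C1-OH, C6-OH, C7-OH | O[C@@H]1[C@H](C#C[Si](C(C)C)(C(C)C)C(C)C)C[C@@H](O2)[C@H](C)[C@@](O)(C2=O)[C@H]1O | intermediate
18 | bridged lactol (anomers) | O[C@@H]1[C@H](C#C[Si](C(C)C)(C(C)C)C(C)C)C[C@@H](O2)[C@H](C)[C@@](O)(C2O)[C@H]1O | intermediate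
19 | bridged methyl acetal (anomers) | O[C@@H]1[C@H](C#C[Si](C(C)C)(C(C)C)C(C)C)C[C@@H](O2)[C@H](C)[C@@](O)(C2OC)[C@H]1O | intermediate
20 | terminal alkyne, bridged methyl acetal | O[C@@H]1[C@H](C#C)C[C@@H](O2)[C@H](C)[C@@](O)(C2OC)[C@H]1O | intermediate
21 | cis-fused alpha-methylene-gamma-lactone with bridged methyl acetal, C7-OH the only secondary alcohol | C=C1C(=O)O[C@@H]2[C@H]1C[C@@H](O3)[C@H](C)[C@@](O)(C3OC)[C@H]2O | intermediate
22 | isovaleric anhydride | CC(C)CC(=O)OC(=O)CC(C)C | starting material
23 | C7 isovalerate, bridged methyl acetal | C=C1C(=O)O[C@@H]2[C@H]1C[C@@H](O3)[C@H](C)[C@@](O)(C3OC)[C@H]2OC(=O)CC(C)C | intermediate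
24 | C7 isovalerate, bridged lactol | C=C1C(=O)O[C@@H]2[C@H]1C[C@@H](O3)[C@H](C)[C@@](O)(C3O)[C@H]2OC(=O)CC(C)C | intermediate
25 | (E)-1-bromopropene | C/C=C/Br | starting material
26 | open hydroxy aldehyde (C6-CHO, C4-OH) | C=C1C(=O)O[C@@H]2[C@H]1C[C@@H](O)[C@H](C)[C@@](O)(C=O)[C@H]2OC(=O)CC(C)C | intermediate
27 | (E)-allylic alcohol, either carbinol epimer | C=C1C(=O)O[C@@H]2[C@H]1C[C@@H](O)[C@H](C)[C@@](O)(C(O)/C=C/C)[C@H]2OC(=O)CC(C)C | intermediate
28 | CNP0186412.1, (3aS,5R,6S,7S,8S,8aR)-7-[(E)-but-2-enoyl]-5,7-dihydroxy-6-methyl-3-methylidene-2-oxooctahydro-2H-cyclohepta[b]furan-8-yl 3-methylbutanoate | C=C1C(=O)O[C@@H]2[C@H]1C[C@@H](O)[C@H](C)[C@@](O)(C(=O)/C=C/C)[C@H]2OC(=O)CC(C)C | target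

## Step count

- Total step count: 20
- Longest linear sequence: 18 (steps 1 to 3 and 6 to 20)

## Steps most likely to fail

**1. Step 6.**
- *Risk.* Cyclopropanation of the crowded trisubstituted enol silane may be slower than carbenoid dimerisation, attack at the vinylogous carbon or silyl transfer after the first C-C bond. The enantioselectivity may also erode with the new substitution.
- *Fallback, from 8 and back at 10.* The cyclopropane is assembled in stages by known reactions.
- 8 is cyclopropanated at its siloxy alkene with methyl diazoacetate under a monovalent-copper bis(oxazoline) catalyst (CuOTf, t-Bu-box, ligand antipode chosen for the C5 configuration). This is the established asymmetric route from silyl enol ethers and 2-siloxydienes to 2-siloxycyclopropanecarboxylates. It gives the siloxy(alkenyl)cyclopropane ester F1, whose ester-bearing carbon may be either epimer.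
- LiN(i-Pr)2 at -78 °C forms the cyclopropyl ester enolate. N-methoxy-N-methyl-2-(4-methoxybenzyloxy)acetamide acylates it on the face away from OTES and CH3 to give the cyclopropyl keto ester F2, with the acyl group cis to the alkenyl arm.
- TBSOTf and Et3N, as in step 3, turn this ketone into its Z enol silane, which is 9, and warming gives 10.

**2. Step 9.**
- *Risk.* Oxygen transfer to the tetrasubstituted, ester-deactivated and doubly flanked alkene may be slow. O-to-O silyl migration from C7-O to C1-O could then remove both the directing group and the enol silane, or undirected attack from the open upper face could erode the facial selectivity.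
- *Fallback, from 12 and back at 15.* Direction by a free hydroxyl is replaced by control through molecular shape.
- C1-OH of 12 is closed across the ring onto the C4 ketone and capped (MeOH, PPTS, 3 Å molecular sieves) as the oxygen-bridged methyl ketal F3. This is an 8-oxabicyclo[3.2.1]octene with its oxygen bridge on the lower face.
- In F3 no hydroxyl is left for silyl migration, C5 is no longer next to a ketone, and the upper (endo) face of C6=C7 is screened by the C2-C3 bridge.
- An ordinary Rubottom oxidation with dimethyldioxirane (acetone-CH2Cl2, low temperature) should therefore come from the exo lower face and give the bridged alpha-siloxy ketone F4.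
- Aqueous HF in MeCN then removes the silyl group and hydrolyses the ketal to 15.

**3. Step 19.**
- *Risk.* The lactol may release too little of the hindered, fully alpha-substituted aldehyde. The alkenyl bromide may enter the nickel cycle slowly. The chromium alkoxide may set off migration of the isovaleryl group to a neighbouring oxygen.
- *Fallback, from 17 and back at 28.* The C-C bond is made earlier, at the carboxyl oxidation level, so that steps 13, 19 and 20 are no longer needed.
- (E)-Prop-1-enyllithium (25, t-BuLi, Et2O, -78 °C, retention of geometry) is used in excess, three equivalents being spent on the hydroxyls. It adds once to the lactone carbonyl of 17, the bicyclic lithium hemiketal resisting a second addition, to give the propenyl hemiketal F5.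
- MeOH with PPTS gives the propenyl methyl ketal F6.
- Bu4NF gives the terminal alkyne ketal F7.
- Cyclocarbonylation as in step 16 gives the methylene lactone ketal F8.
- Acylation with 22 as in step 17 gives the isovalerate ketal F9.
- Dilute aqueous acid opens the allylic ketal directly to 28.

Further compounds
F1 | step 6 | methyl 3-methyl-2-(triethylsilyloxy)-2-[(E)-4-(triisopropylsilyl)but-1-en-3-ynyl]cyclopropanecarboxylate, CH3 cis to OTES, ester carbon either epimer | COC(=O)C1[C@@H](C)[C@]1(O[Si](CC)(CC)CC)/C=C/C#C[Si](C(C)C)(C(C)C)C(C)C
F2 | step 6 | cyclopropyl keto ester, C6 bearing CO2Me and C(=O)CH2OPMB, acyl group cis to the enynyl arm | COC(=O)[C@@]1(C(=O)COCc2ccc(OC)cc2)[C@@H](C)[C@]1(O[Si](CC)(CC)CC)/C=C/C#C[Si](C(C)C)(C(C)C)C(C)C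
F3 | step 9 | oxygen-bridged methyl ketal (C1-O-C4 bridge on the lower face, C4-OCH3 on the upper face), C6=C7 TBS enol ether | O1[C@@H]2[C@H](C#C[Si](C(C)C)(C(C)C)C(C)C)C[C@@]1(OC)[C@H](C)C(C(=O)OC)=C2O[Si](C)(C)C(C)(C)C
F4 | step 9 | oxygen-bridged methyl ketal with C6-OTBS on the lower face and C7 ketone | O1[C@@H]2[C@H](C#C[Si](C(C)C)(C(C)C)C(C)C)C[C@@]1(OC)[C@H](C)[C@@](O[Si](C)(C)C(C)(C)C)(C(=O)OC)C2=O
F5 | step 19 | bridged (E)-propenyl hemiketal triol | O[C@@H]1[C@H](C#C[Si](C(C)C)(C(C)C)C(C)C)C[C@@H](O2)[C@H](C)[C@@](O)(C2(O)/C=C/C)[C@H]1O
F6 | step 19 | bridged (E)-propenyl methyl ketal triol | O[C@@H]1[C@H](C#C[Si](C(C)C)(C(C)C)C(C)C)C[C@@H](O2)[C@H](C)[C@@](O)(C2(OC)/C=C/C)[C@H]1O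
F7 | step 19 | terminal alkyne, bridged (E)-propenyl methyl ketal | O[C@@H]1[C@H](C#C)C[C@@H](O2)[C@H](C)[C@@](O)(C2(OC)/C=C/C)[C@H]1O
F8 | step 19 | alpha-methylene-gamma-lactone, bridged (E)-propenyl methyl ketal, free C7-OH | C=C1C(=O)O[C@@H]2[C@H]1C[C@@H](O3)[C@H](C)[C@@](O)(C3(OC)/C=C/C)[C@H]2O
F9 | step 19 | C7 isovalerate, bridged (E)-propenyl methyl ketal | C=C1C(=O)O[C@@H]2[C@H]1C[C@@H](O3)[C@H](C)[C@@](O)(C3(OC)/C=C/C)[C@H]2OC(=O)CC(C)C
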